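**Route in one sentence:** a mirror-symmetric ring A aryllithium, made by metalation of 5-methoxyresorcinol bis(methoxymethyl) ether at the carbon between its two acetal oxygens, is acylated by an enantiopure trans-3-phenylglycidic N-methoxy-N-methylamide, so that the C4–C4a bond is formed with C2 and C3 already present as an oxirane.

## Structural features

The target is a trans-dihydroflavonol (3-hydroxyflavanone): a chroman-4-one in which benzo ring A is fused to pyranone ring C at C4a–C8a, with an unsubstituted phenyl ring B on C2. Ring A is a fully differentiated phloroglucinol: a free hydroxyl at C5 (hydrogen-bonded to the C4 carbonyl), a methoxy group at C7, a prenyl group at C8, the ring oxygen O1 at C8a, and hydrogen only at C6. The two stereocentres, C2 (R, benzylic, bearing O1) and C3 (R, secondary alcohol next to the C4 ketone), are adjacent and trans. Fragile points are the α-ketol/β-aryloxy ketone (base can expel O1 from the C3 enolate, contract ring C to a benzofuranone or allow air oxidation to the flavonol), the epimerisable C3, and the acid- and oxidant-sensitive trisubstituted prenyl alkene. The difficulty is twofold: an enantiopure C2/C3 pair must be built beside an aroyl group flanked by two ortho oxygens (C5 and C8a), which is hindered and twisted; and the prenyl group must reach C8 and not C6, while the two ortho oxygens take different roles (O1 in ring C, O5 free). The key step exploits two features. First, C4a is the one ring A carbon that lies between two oxygen-bearing carbons (C5 and C8a) and carries C4, so in a ring A piece without the C8 substituent it sits on a mirror plane and is the unique doubly activated C–H. Second, the C4(=O)–C3(OH)–C2(OAr)Ph array of ring C is an anti-opened trans-3-phenylglycidoyl unit, so both stereocentres can arrive inside the acyl donor; the C8 question is left to the para relation of O5 and C8.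

## Logic of the disconnections

14 is cut at the C8–C1″ bond of the prenyl group. Direct C-prenylation cannot tell C6 from C8, but O5 is para to C8, so the five-carbon unit is moved back to O5, giving 11. The gain is that every earlier ring A intermediate carries no carbon substituent at C6 or C8. The demand is that two consecutive sigmatropic shifts (O5 to C6, then C6 to C8, through 12 and 13) run to the end without stopping at C6 and without harming the α-ketol.

11 is cut at the O5–C1″ ether bond to give 10. The C5 hydroxyl is the only phenol of 10, so no protecting group is needed. The demand is O-alkylation of a chelated phenol under a base mild enough for the α-ketol.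

10 is cut at the O1–C2 bond. The anti relation of O1 on C2 and the hydroxyl on C3 is what SN2 opening of a trans-oxirane gives, so 10 goes back to 9 and, with both phenols masked, to 8. The gain is that ring C and the C2 configuration are traced to an oxirane of fixed geometry, and that the two ortho oxygens of 9 are equivalent, so ring closure has no regiochemical choice. The demand is 6-endo attack at the benzylic carbon with inversion, in preference to 5-exo attack or ionisation.

8 is cut at the C4–C4a bond (key disconnection) to give 6 and 5, with 7 as the adduct between them. The cut separates an achiral, mirror-symmetric ring A nucleophile from a small acyl donor that holds both stereocentres, so no asymmetric reaction has to be run on the hindered diortho-substituted aryl ketone. The demand is metalation at the one carbon between the two acetal oxygens, and acylation that leaves the oxirane and its C–H untouched.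

6 goes back to 2 by replacing lithium with hydrogen, and 2 is cut at its two O–CH2 acetal bonds to give 1. The acetals are chosen because they direct the metalation and leave under the same acid that closes ring C. The demand is only complete double protection.

5 is cut at the amide C–N bond to give 4, and 4 is taken back one oxidation level at the carboxyl carbon to 3. 3 is the product of a reagent-controlled allylic alcohol epoxidation, the substrate class on which that reaction is most reliable, and sets both stereocentres in one event. The demand is oxidation and coupling that neither open the oxirane nor allow the glycidic acid to decarboxylate.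

## Other disconnections considered

Alternative 1: the first route that comes to mind cuts C2–C3 (aldol) and then O1–C2. Forward, a Claisen–Schmidt condensation would give chalcone A1, catalytic asymmetric nucleophilic epoxidation would give A2, and deprotection would close ring C. The chosen plan is preferred on three grounds. The enone of A1 is flanked by two ortho alkoxy groups, is twisted out of the aryl plane and is electron-rich, so hydroperoxide conjugate addition under a chiral catalyst would rest on its least favourable substrate class. After deprotection of A2 both ortho hydroxyls can open the oxirane, so 6- and 8-prenyl isomers are both expected. The prenylated methyl ketone behind A1 needs a regioselective C-prenylation of its own.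

Alternative 2: cut the C3–O bond last. Forward, an enantioselective intramolecular oxa-Michael addition would give flavanone A3, and its C3 enolate or silyl enol ether would be hydroxylated trans to the phenyl group. The C3 enolate of A3 is the very species that expels O1 by E1cB ring opening, so the C2 stereocentre is at risk in the step meant to use it. The electrophilic oxygen sources that hydroxylate enolates (peracids, dioxiranes) also attack the trisubstituted prenyl alkene. Phenol protection adds steps, and the C8 regiochemistry is not addressed at all.

Alternative 3: cut the C2–C1′ bond to ring B. Forward, a phenylboron reagent would add enantioselectively to the 3-silyloxychromone A4 under a chiral Pd(OCOCF3)2–pyridine-oxazoline catalyst, followed by protonation at C3 and desilylation. C2 of A4 is the β-carbon of an enone fed by two oxygen donors (O1 and the C3 oxygen) and is part of a trisubstituted alkene, so migratory insertion should be slow. C3 would be set only by protonation of an enolate that can also open ring C. Known conjugate arylations of chromones have C3 unsubstituted, so the key step would be an untested extension, and A4 needs the same C8 regiocontrol. The chosen plan reaches the same bonds with known reaction types.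

Key step: step 4

Assumption: 3 is bought as the single (2S,3S) enantiomer (the Sharpless epoxidation product of cinnamyl alcohol with L-(+)-tartrate); its enantiomeric purity sets that of 14.

## Steps

Step 1
Reactants: 1 5-methoxyresorcinol (5-methoxybenzene-1,3-diol)
Product: 2 1-methoxy-3,5-bis(methoxymethoxy)benzene
Conditions: NaH (2.4 equiv), MOMCl (2.4 equiv), DMF, 0 °C to rt
Reagents that add atoms: chloromethyl methyl ether (MOMCl), COCCl
Why: Williamson-type O-alkylation of both phenoxides; the acetals are chosen because they direct the lithiation of step 4 and leave under the acid that closes ring C in step 5. 2 keeps the mirror plane of 1, so the two protected oxygens stay equivalent.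

Step 2
Reactants: 3 (2S,3S)-3-phenylglycidol [(2S,3S)-(3-phenyloxiran-2-yl)methanol]
Product: 4 (2R,3S)-3-phenyloxirane-2-carboxylic acid
Conditions: TEMPO (20 mol %), PhI(OAc)2 (2.2 equiv), MeCN–H2O 1:1, 0 °C to rt; extracted cold and used at once
Reagents that add atoms: water, O
Why: TEMPO/PhI(OAc)2 oxidation of a primary alcohol through the aldehyde hydrate to the acid, under near-neutral conditions that should leave the oxirane closed. No bond to either stereocentre is touched; the C2 descriptor changes from S to R only because the carboxyl group outranks C3. The acid is not stored because glycidic acids decarboxylate on warming.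

Step 3
Reactants: 4 (2R,3S)-3-phenyloxirane-2-carboxylic acid
Product: 5 (2R,3S)-N-methoxy-N-methyl-3-phenyloxirane-2-carboxamide
Conditions: MeNH(OMe)·HCl (1.2 equiv), EDC·HCl (1.2 equiv), HOBt (1.2 equiv), N-methylmorpholine (2.4 equiv), CH2Cl2, 0 °C
Reagents that add atoms: N,O-dimethylhydroxylamine hydrochloride, CNOC.Cl
Why: Carbodiimide/HOBt amidation at 0 °C. The oxirane C–H next to the activated carboxyl is not acidic enough for an amine base to epimerise it, so the trans (2R,3S) configuration should be kept.

Step 4
Reactants: 2 1-methoxy-3,5-bis(methoxymethoxy)benzene; 5 (2R,3S)-N-methoxy-N-methyl-3-phenyloxirane-2-carboxamide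
Product: 8 [4-methoxy-2,6-bis(methoxymethoxy)phenyl][(2R,3S)-3-phenyloxiran-2-yl]methanone, via aryllithium 6 (not isolated), via lithium carbinolamine adduct 7 (not isolated)
Conditions: 2 (1.3 equiv), n-BuLi (1.2 equiv), THF, 0 °C, 1 h; then 5 (1.0 equiv), −78 to −30 °C; sat. aq. NH4Cl
Reagents that add atoms: none
Why: Directed ortho-metalation followed by a Weinreb ketone synthesis, a known pairing for 2,6-dialkoxyaryllithiums and for α,β-epoxy N-methoxy-N-methylamides. n-BuLi is held by both methoxymethyl ethers of 2 and removes the one hydrogen between them, on the mirror plane, so a single aryllithium 6 should form; each of the two other ring hydrogens has one weaker methoxy neighbour. 6 adds to the amide carbonyl of 5 to give the five-membered O–Li–OMe chelate 7, which does not collapse before the aqueous quench, so no ketone meets base: no second addition and no enolisation beside the oxirane. The step closes no ring; it forms the C4–C4a bond, and ring C is closed from its product in step 5 by 6-endo attack of the C8a oxygen on C2. No lasting stereocentre is created (the carbinolamine carbon of 7 is lost on quench): C3 and the future C2 arrive as a pair in the oxirane of 5, and neither oxirane C–O bond nor the oxirane C–H is touched at −78 °C. The selectivity needed is carbonyl attack over oxirane opening and over proton transfer; a chelated aryllithium at low temperature should prefer the amide carbonyl, and oxirane opening by organolithiums needs a Lewis acid that is absent. Because 2 is mirror-symmetric about the C4a–C7 axis, the acyl group enters without regiochemical choice and both ortho oxygens stay equivalent until ring closure.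

Step 5
Reactants: 8 [4-methoxy-2,6-bis(methoxymethoxy)phenyl][(2R,3S)-3-phenyloxiran-2-yl]methanone
Product: 10 (2R,3R)-3,5-dihydroxy-7-methoxy-2-phenyl-2,3-dihydro-4H-chromen-4-one (alpinone), via bis-phenol epoxy ketone 9 (not isolated)
Conditions: TsOH·H2O (1.0 equiv), MeOH–THF 1:1, 50 °C
Reagents that add atoms: none
Why: Acid-catalysed acetal exchange frees both phenols (9); a phenol then opens the protonated oxirane at the benzylic carbon in a 6-endo-tet closure with inversion, the known acid cyclisation of 2′-hydroxychalcone epoxides to trans-dihydroflavonols. Under acid the benzylic C–O bond is the weaker one and the carbon next to the carbonyl is deactivated, so 6-endo should beat 5-exo; inversion of the (S) benzylic carbon beside the untouched (R) carbinol carbon gives the (2R,3R) trans isomer. A sulfonic acid is used so that no nucleophilic counter-ion opens the oxirane first, and the two phenols are equivalent, so either closes to the same product.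

Step 6
Reactants: 10 (2R,3R)-3,5-dihydroxy-7-methoxy-2-phenyl-2,3-dihydro-4H-chromen-4-one
Product: 11 (2R,3R)-3-hydroxy-7-methoxy-5-[(3-methylbut-2-en-1-yl)oxy]-2-phenyl-2,3-dihydro-4H-chromen-4-one
Conditions: prenyl bromide (1.5 equiv), K2CO3 (2 equiv), DMF, rt, argon
Reagents that add atoms: 1-bromo-3-methylbut-2-ene (prenyl bromide), CC(C)=CCBr
Why: Williamson ether synthesis on the only phenol of 10; carbonate deprotonates the chelated C5 phenol but not the C3 alcohol, and DMF loosens the O5–H···O=C4 hydrogen bond. Room temperature and exclusion of air are meant to keep the base-sensitive α-ketol from ring opening or oxidation; the stereocentres are not involved.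

Step 7
Reactants: 11 (2R,3R)-3-hydroxy-7-methoxy-5-[(3-methylbut-2-en-1-yl)oxy]-2-phenyl-2,3-dihydro-4H-chromen-4-one
Product: 14 (2R,3R)-3,5-dihydroxy-7-methoxy-8-(3-methylbut-2-en-1-yl)-2-phenyl-2,3-dihydro-4H-chromen-4-one, via C6 dienone 12 (not isolated), via C8 dienone 13 (not isolated)
Conditions: Eu(fod)3 (10 mol %; fod = 6,6,7,7,8,8,8-heptafluoro-2,2-dimethyloctane-3,5-dionate), NaHCO3, PhCl, 85 °C
Reagents that add atoms: none
Why: Lanthanide-catalysed aromatic Claisen rearrangement followed by a Cope rearrangement (para-Claisen–Cope), a known reaction type for 5-O-prenyl flavonoids. The first [3,3] shift can only end at C6 (C4a is substituted) and gives 12 with a crowded 1,1-dimethylallyl group; a second [3,3] shift across C7 moves it to C8, para to O5, as a normal prenyl group (13), and enolisation restores ring A and the O5–H···O=C4 hydrogen bond. The medium is neutral and nothing acts on C2 or C3, so the trans (2R,3R) pair should be carried through.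

## Compound list

1 | 5-methoxyresorcinol (5-methoxybenzene-1,3-diol) | COc1cc(O)cc(O)c1 | starting material
2 | 1-methoxy-3,5-bis(methoxymethoxy)benzene | COCOc1cc(OC)cc(OCOC)c1 | intermediate
3 | (2S,3S)-3-phenylglycidol [(2S,3S)-(3-phenyloxiran-2-yl)methanol] | OC[C@@H]1O[C@H]1c1ccccc1 | starting material
4 | (2R,3S)-3-phenyloxirane-2-carboxylic acid | OC(=O)[C@@H]1O[C@H]1c1ccccc1 | intermediate
5 | (2R,3S)-N-methoxy-N-methyl-3-phenyloxirane-2-carboxamide | CON(C)C(=O)[C@@H]1O[C@H]1c1ccccc1 | intermediate
6 | [4-methoxy-2,6-bis(methoxymethoxy)phenyl]lithium | [Li]c1c(OCOC)cc(OC)cc1OCOC | intermediate (not isolated)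
7 | lithium [4-methoxy-2,6-bis(methoxymethoxy)phenyl][methoxy(methyl)amino][(2R,3S)-3-phenyloxiran-2-yl]methanolate (carbinolamine carbon unassigned) | COCOc1cc(OC)cc(OCOC)c1C(O[Li])(N(C)OC)[C@@H]1O[C@H]1c1ccccc1 | intermediate (not isolated)
8 | [4-methoxy-2,6-bis(methoxymethoxy)phenyl][(2R,3S)-3-phenyloxiran-2-yl]methanone | COCOc1cc(OC)cc(OCOC)c1C(=O)[C@@H]1O[C@H]1c1ccccc1 | intermediate
9 | (2,6-dihydroxy-4-methoxyphenyl)[(2R,3S)-3-phenyloxiran-2-yl]methanone | COc1cc(O)c(C(=O)[C@@H]2O[C@H]2c2ccccc2)c(O)c1 | intermediate (not isolated)
10 | (2R,3R)-3,5-dihydroxy-7-methoxy-2-phenyl-2,3-dihydro-4H-chromen-4-one (alpinone) | COc1cc(O)c2c(c1)O[C@H](c1ccccc1)[C@@H](O)C2=O | intermediate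
11 | (2R,3R)-3-hydroxy-7-methoxy-5-[(3-methylbut-2-en-1-yl)oxy]-2-phenyl-2,3-dihydro-4H-chromen-4-one | COc1cc(OCC=C(C)C)c2c(c1)O[C@H](c1ccccc1)[C@@H](O)C2=O | intermediate
12 | (2R,3R)-3-hydroxy-7-methoxy-6-(2-methylbut-3-en-2-yl)-2-phenyl-2,3-dihydro-4H-chromene-4,5(6H)-dione (C6 unassigned) | COC=1C(C(C)(C)C=C)C(=O)C2=C(C=1)O[C@H](c1ccccc1)[C@@H](O)C2=O | intermediate (not isolated)
13 | (2R,3R)-3-hydroxy-7-methoxy-8-(3-methylbut-2-en-1-yl)-2-phenyl-2,3-dihydro-4H-chromene-4,5(8H)-dione (C8 unassigned) | COC1=CC(=O)C2=C(C1CC=C(C)C)O[C@H](c1ccccc1)[C@@H](O)C2=O | intermediate (not isolated)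
14 | (2R,3R)-3,5-dihydroxy-7-methoxy-8-(3-methylbut-2-en-1-yl)-2-phenyl-2,3-dihydro-4H-chromen-4-one | COc1cc(O)c2c(c1CC=C(C)C)O[C@H](c1ccccc1)[C@@H](O)C2=O | target

## Step count and uncertain steps

Total: 7 steps. Longest linear sequence: 6 steps (3 → 4 → 5 → 8 → 10 → 11 → 14); the ring A branch (1 → 2) joins at step 4.

**Step 4 (key step).** The most likely failure is proton transfer in place of addition. 6 is shielded by two ortho acetal groups and may act as a base toward the N-methoxy group of 5 (loss of formaldehyde) or toward the oxirane C–H, which would return 2 and consume 5. Fallback, from 3 and 6, back to the route at 8: 3 is oxidised (SO3·pyridine, DMSO, Et3N, 0 °C) to (2R,3S)-3-phenyloxirane-2-carbaldehyde F1. The more electrophilic aldehyde takes up 6 at −78 °C to give [4-methoxy-2,6-bis(methoxymethoxy)phenyl][(2S,3S)-3-phenyloxiran-2-yl]methanol F2 as both carbinol epimers. Dess–Martin periodinane (NaHCO3, CH2Cl2) then oxidises both epimers to 8.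

**Step 5.** Three processes may compete with the wanted closure: opening of the oxirane by the solvent before a phenol is free, 5-exo attack at the carbon next to the carbonyl, and ionisation at the benzylic carbon with loss of the inversion (cis isomer or aroyl shift). All arise because deprotection and ring closure share one acidic medium. Fallback, from 6 (made from 2 as in step 4), back at 10, using a syn diol and a Mitsunobu closure in place of the oxirane:
- Purchased methyl (2R,3S)-2,3-dihydroxy-3-phenylpropanoate F3 is converted (2,2-dimethoxypropane, TsOH) into methyl (4R,5S)-2,2-dimethyl-5-phenyl-1,3-dioxolane-4-carboxylate F4.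
- MeNH(OMe)·HCl and i-PrMgCl (THF, −20 °C) give (4R,5S)-N-methoxy-N,2,2-trimethyl-5-phenyl-1,3-dioxolane-4-carboxamide F5.
- 6 is acylated by F5 to [4-methoxy-2,6-bis(methoxymethoxy)phenyl][(4R,5S)-2,2-dimethyl-5-phenyl-1,3-dioxolan-4-yl]methanone F6.
- TsOH·H2O in aqueous MeOH removes acetonide and acetals to give (2R,3S)-1-(2,6-dihydroxy-4-methoxyphenyl)-2,3-dihydroxy-3-phenylpropan-1-one F7.
- PPh3/DIAD (THF, 0 °C) closes ring C by SN2 displacement of the activated benzylic hydroxyl with inversion, giving 10.

**Step 6.** Base-induced ring opening, ring contraction or air oxidation of the α-ketol may outrun alkylation, because the chelated C5 phenol reacts slowly. Fallback, from 10, back at 11: Mitsunobu etherification with 3-methylbut-2-en-1-ol (PPh3, DIAD, THF, 0 °C), which activates the allylic alcohol under neutral conditions and needs no phenoxide. It makes no new compound.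

**Step 7.** The sequence may stop after the first shift: if 12 enolises before the Cope shift, the allyl unit stays on C6 in its rearranged form. The α-ketol may also dehydrate at 85 °C on the Lewis acid. Fallback, from 2, back at 14, with the prenyl group placed before acylation and the methyl groups exchanged at the end:
- 2 is lithiated (n-BuLi, THF, 0 °C) and alkylated with prenyl bromide (CuBr·SMe2 cat.) to give 5-methoxy-1,3-bis(methoxymethoxy)-2-(3-methylbut-2-en-1-yl)benzene F8.
- The two remaining ring hydrogens of F8 are equivalent. A second lithiation and acylation with 5 give [6-methoxy-2,4-bis(methoxymethoxy)-3-(3-methylbut-2-en-1-yl)phenyl][(2R,3S)-3-phenyloxiran-2-yl]methanone F9.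
- Mild acid (TsOH·H2O, MeOH, rt) frees the single ortho phenol, which sits next to the prenyl group. It closes to (2R,3R)-3,7-dihydroxy-5-methoxy-8-(3-methylbut-2-en-1-yl)-2-phenyl-2,3-dihydro-4H-chromen-4-one F10.
- MeI/K2CO3 (acetone) methylates the C7 phenol to give (2R,3R)-3-hydroxy-5,7-dimethoxy-8-(3-methylbut-2-en-1-yl)-2-phenyl-2,3-dihydro-4H-chromen-4-one F11.
- MgI2·OEt2 (THF, 50 °C) removes only the C5 methyl group, which is chelated to the C4 carbonyl, to give 14.

## Further compounds

F1 | step 4 | (2R,3S)-3-phenyloxirane-2-carbaldehyde | O=C[C@@H]1O[C@H]1c1ccccc1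
F2 | step 4 | [4-methoxy-2,6-bis(methoxymethoxy)phenyl][(2S,3S)-3-phenyloxiran-2-yl]methanol (both carbinol epimers) | COCOc1cc(OC)cc(OCOC)c1C(O)[C@@H]1O[C@H]1c1ccccc1
F3 | step 5 | methyl (2R,3S)-2,3-dihydroxy-3-phenylpropanoate (purchased) | COC(=O)[C@H](O)[C@@H](O)c1ccccc1
F4 | step 5 | methyl (4R,5S)-2,2-dimethyl-5-phenyl-1,3-dioxolane-4-carboxylate | COC(=O)[C@@H]1OC(C)(C)O[C@H]1c1ccccc1
F5 | step 5 | (4R,5S)-N-methoxy-N,2,2-trimethyl-5-phenyl-1,3-dioxolane-4-carboxamide | CON(C)C(=O)[C@@H]1OC(C)(C)O[C@H]1c1ccccc1
F6 | step 5 | [4-methoxy-2,6-bis(methoxymethoxy)phenyl][(4R,5S)-2,2-dimethyl-5-phenyl-1,3-dioxolan-4-yl]methanone | COCOc1cc(OC)cc(OCOC)c1C(=O)[C@@H]1OC(C)(C)O[C@H]1c1ccccc1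
F7 | step 5 | (2R,3S)-1-(2,6-dihydroxy-4-methoxyphenyl)-2,3-dihydroxy-3-phenylpropan-1-one | COc1cc(O)c(C(=O)[C@H](O)[C@@H](O)c2ccccc2)c(O)c1
F0 | step 6 | none | none
F8 | step 7 | 5-methoxy-1,3-bis(methoxymethoxy)-2-(3-methylbut-2-en-1-yl)benzene | COCOc1cc(OC)cc(OCOC)c1CC=C(C)C
F9 | step 7 | [6-methoxy-2,4-bis(methoxymethoxy)-3-(3-methylbut-2-en-1-yl)phenyl][(2R,3S)-3-phenyloxiran-2-yl]methanone | COCOc1cc(OC)c(C(=O)[C@@H]2O[C@H]2c2ccccc2)c(OCOC)c1CC=C(C)C
F10 | step 7 | (2R,3R)-3,7-dihydroxy-5-methoxy-8-(3-methylbut-2-en-1-yl)-2-phenyl-2,3-dihydro-4H-chromen-4-one | COc1cc(O)c(CC=C(C)C)c2c1C(=O)[C@H](O)[C@@H](c1ccccc1)O2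
F11 | step 7 | (2R,3R)-3-hydroxy-5,7-dimethoxy-8-(3-methylbut-2-en-1-yl)-2-phenyl-2,3-dihydro-4H-chromen-4-one | COc1cc(OC)c(CC=C(C)C)c2c1C(=O)[C@H](O)[C@@H](c1ccccc1)O2
A1 | alternative 1 | (E)-1-[4-methoxy-2,6-bis(methoxymethoxy)-3-(3-methylbut-2-en-1-yl)phenyl]-3-phenylprop-2-en-1-one | COCOc1cc(OC)c(CC=C(C)C)c(OCOC)c1C(=O)/C=C/c1ccccc1
A2 | alternative 1 | [4-methoxy-2,6-bis(methoxymethoxy)-3-(3-methylbut-2-en-1-yl)phenyl][(2R,3S)-3-phenyloxiran-2-yl]methanone | COCOc1cc(OC)c(CC=C(C)C)c(OCOC)c1C(=O)[C@@H]1O[C@H]1c1ccccc1
A3 | alternative 2 | (2S)-5-hydroxy-7-methoxy-8-(3-methylbut-2-en-1-yl)-2-phenyl-2,3-dihydro-4H-chromen-4-one | COc1cc(O)c2c(c1CC=C(C)C)O[C@H](c1ccccc1)CC2=O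
A4 | alternative 3 | 3-[(tert-butyldimethylsilyl)oxy]-5-hydroxy-7-methoxy-8-(3-methylbut-2-en-1-yl)-4H-chromen-4-one | COc1cc(O)c2c(c1CC=C(C)C)OC=C(O[Si](C)(C)C(C)(C)C)C2=O
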